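I began with an easy step: I turned the asked share round and worked with the fraction left, the part of over-reaction product plus target still standing as target.

| flask | substrate | remark | time |
|---|---|---|---|
| autumn | 0.50 mM | the very flask that is asked about, followed so far |  |
| noon | 0.75 mM | run made earlier |  |
| flask | 0.50 mM |  | 2.0 min |

- share of over-reaction product in over-reaction product plus target at 3.0 s
- share of over-reaction product in over-reaction product plus target at 20 s
- share of over-reaction product in over-reaction product plus target at 2.0 min

- autumn (time / s: over-reaction product / %, target / %): 10.0: 0.7, 4.3; 12.0: 1.7, 3.8; 20.0: 3.7, 5.4; 40.0: 10.2, 5.8; 60.0: 17.5, 7.4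
- noon (time / s: over-reaction product / %, target / %): 10.0: 1.8, 3.6; 15.0: 1.9, 5.6; 25.0: 5.8, 6.4; 40.0: 9.5, 7.0; 80.0: 25.2, 7.8; 120: 40.4, 7.1

(standard deviation of a reading: 0.5 percentage points)

I then tried each input in turn. The charge looked harmless: at 40.0 s the autumn run (0.50 mM) showed 10.2% product and the noon run (0.75 mM) 9.5%, a gap of 0.7 percentage points against a scatter of 0.5 points, so I used noon's percentages for the autumn flask. Noon's last reading left 14.9% as target, and there a slip in the target reading moves the share 5.69 times as far as the same slip in the product reading, so the target reading had to be good. At 3.0 s there is no reading, so I needed the over-reaction constant k_O, the product gained per second divided by the target standing, which noon's last two readings put at 0.0510 s⁻¹. With target taken as rising in a straight line from zero, product over target is k_O·t/2, and turned into a share of the two that gave me 7.11%. My other two shares were read from runs: 40.7% at 20 s from autumn, and 85.1% at 2.0 min from noon.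

The forecast gave 8%, 38% and 85.5%, noting that “the two runs overlay despite the different starting concentrations”.

The flask gave 7.04%, 38.9% and 85.0%.

    intermediate A → target (k = 0.0228 s⁻¹)
    substrate ⇌ dormant form (K = 0.955, k = 0.0902 s⁻¹)
    target → over-reaction product (k = 0.0509 s⁻¹)
    intermediate B ⇌ target (K = 1.21, k = 0.0222 s⁻¹)
    substrate ⇌ intermediate A (K = 0.361, k = 1.40 s⁻¹)
    substrate → intermediate B (k = 0.0113 s⁻¹)

The k_O read from noon puts the half-life of target, by its step to over-reaction product, at 13.6 s, shorter than the 0.52 min of intermediate B in the autumn flask at 2.00 min by its forward step to target, and at 1.13 min target in that flask was near a quasi-steady state, made 1.02 times as fast as it was used up. For the neighbour flask charged with 2.0 mM, the same share from k_O·t/2 is again 7.11% at 3.0 s, and that flask stood at 7.04%.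

(The numbers in the tables were computed on assumed constants, noise included.)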